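**Retrosynthetic overview**

- Feature: the quaternary carbon of the 2-methylbut-3-en-2-yl group on C8 of ring A lies between C7–OH and C8a–O1. It is read as C3 of a benzofuran-2(3H)-one built on the phloroglucinol ring, whose lactone carbonyl carbon becomes the vinyl CH and whose ring oxygen becomes O1 of ring C.
- Late disconnections: the three MOM ethers; the C3–OH/C4=O oxidation level of ring C from a 2-aryl-3-nitro-2H-chromene with alkaline H2O2; the O1–C2 and C3–C4 bonds from a salicylaldehyde and a 4-oxygenated β-nitrostyrene (ring B).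
- Middle: the C4a–CHO by magnesium-mediated ortho-formylation; the vinyl group and the free C8a–OH by i-Bu2AlH reduction to the lactol and Wittig methylenation.
- Early: both C–CH3 bonds by double C3-methylation of the bis-MOM lactone enolate; the lactone from phloroglucinol and glyoxylic acid, SnCl2 reduction and MOM protection.
- Ring order: ring A is bought; the auxiliary lactone ring closes in step 1 and is opened in step 6; ring B arrives with the nitrostyrene; ring C closes in step 10 and is oxidised in step 11.

Key step: step 4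

Assumption: the target is the achiral 8-(1,1-dimethylallyl)kaempferol drawn as its 3-hydroxy-4-oxo tautomer. Chiral intermediates are racemic or stereoisomer mixtures, and all their stereocentres are destroyed before the target.

**Route**

Step 1
Reactants: 1 phloroglucinol; 2 glyoxylic acid (monohydrate)
Product: 4 racemic 3,4,6-trihydroxybenzofuran-2(3H)-one, via trihydroxymandelic acid 3 (not isolated)
Conditions: NaOH (aq, 2 equiv), H2O, 0 °C to rt, Ar; then HCl to pH 1, 50 °C
Reagents that add atoms: glyoxylic acid, O=CC(=O)O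
Why: Friedel–Crafts-type hydroxyalkylation of the phloroglucinol phenoxide by the aldehyde of glyoxylate (the hydroxymandelic acid synthesis) should give the mandelic acid, whose carboxyl closes onto an ortho hydroxyl on acidification; the three ring positions are equivalent and the cold alkaline medium holds back a second arylation at the benzylic carbon.

Step 2
Reactants: 4 racemic 3,4,6-trihydroxybenzofuran-2(3H)-one
Product: 5 4,6-dihydroxybenzofuran-2(3H)-one
Conditions: SnCl2·2H2O (3 equiv), conc. HCl/AcOH, 70 °C
Reagents that add atoms: none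
Why: In hot HCl the benzylic hydroxyl should ionise to a quinone-methide-type cation stabilised by the ortho and para oxygens, and divalent tin, present in excess before heating, reduces it to the methylene (reductive dehydroxylation of a hydroxymandelic lactone) while the five-membered lactone stays closed in acid.

Step 3
Reactants: 5 4,6-dihydroxybenzofuran-2(3H)-one; 6 chloromethyl methyl ether
Product: 7 4,6-bis(methoxymethoxy)benzofuran-2(3H)-one
Conditions: MOMCl (2.2 equiv), i-Pr2NEt (2.6 equiv), CH2Cl2/THF, 0 °C
Reagents that add atoms: chloromethyl methyl ether, COCCl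
Why: Williamson-type O-alkylation of the two phenols, which the amine deprotonates faster and more fully than the lactone C3–H, so that a small excess of reagent at 0 °C should stop at the bis-ether without methoxymethylation at C3.

Step 4
Reactants: 7 4,6-bis(methoxymethoxy)benzofuran-2(3H)-one; 8 iodomethane
Product: 10 4,6-bis(methoxymethoxy)-3,3-dimethylbenzofuran-2(3H)-one, via monomethyl lactone 9 (not isolated)
Conditions: NaH (2.5 equiv), MeI (5 equiv), THF, 0 °C to rt; 7 added slowly to base and MeI
Reagents that add atoms: iodomethane, CI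
Why: NaH removes the C3 proton, which is benzylic and alpha to the lactone carbonyl, to give the aromatic 2-oxidobenzofuran enolate, and this attacks iodomethane at carbon in an SN2 step; the monomethyl lactone 9 is deprotonated again and methylated a second time, so both C–CH3 bonds of the future quaternary carbon are made in one flask. The closest known reaction type is the C3,C3-dialkylation of benzofuran-2(3H)-ones and of arylacetic esters under enolate conditions. No ring is closed and no stereocentre is created, because C3 ends with two identical methyl groups. The step needs C- over O-methylation, a complete second alkylation and no self-acylation of the enolate by unreacted lactone: the soft electrophile and the regained lactone carbonyl favour attack at carbon, C3 is the only acidic carbon of 7, and slow addition of 7 to base and a large excess of iodomethane keeps the enolate from meeting free lactone. The MOM ethers are inert to NaH and MeI, and the 4-OMOM group next to C3 is the only steric burden on the second methylation.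

Step 5
Reactants: 10 4,6-bis(methoxymethoxy)-3,3-dimethylbenzofuran-2(3H)-one
Product: 11 racemic 4,6-bis(methoxymethoxy)-3,3-dimethyl-2,3-dihydrobenzofuran-2-ol
Conditions: i-Bu2AlH (1.2 equiv), CH2Cl2, −78 °C; aq KNaC4H4O6 (potassium sodium tartrate)
Reagents that add atoms: none
Why: Partial reduction of a lactone to the lactol with i-Bu2AlH, in which the tetrahedral aluminium hemiacetal is stable at −78 °C and shielded by the neighbouring quaternary carbon, so that hydrolysis should give the lactol without over-reduction to the diol and with the MOM ethers untouched.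

Step 6
Reactants: 11 racemic 4,6-bis(methoxymethoxy)-3,3-dimethyl-2,3-dihydrobenzofuran-2-ol; 12 methyltriphenylphosphonium bromide
Product: 14 3,5-bis(methoxymethoxy)-2-(2-methylbut-3-en-2-yl)phenol, via hydroxy aldehyde 13 (not isolated)
Conditions: Ph3PCH3Br (3.5 equiv), KOtBu (3.3 equiv), THF, 0 °C to 50 °C
Reagents that add atoms: methyltriphenylphosphonium bromide, C[P+](c1ccccc1)(c1ccccc1)c1ccccc1.[Br-]
Why: Wittig methylenation in which base opens the lactol to the phenoxide aldehyde, which has no alpha hydrogen and cannot enolise, and excess Ph3P=CH2 turns its carbonyl into the vinyl group while releasing the phenol that will become O1.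

Step 7
Reactants: 14 3,5-bis(methoxymethoxy)-2-(2-methylbut-3-en-2-yl)phenol; 15 paraformaldehyde
Product: 17 2-hydroxy-4,6-bis(methoxymethoxy)-3-(2-methylbut-3-en-2-yl)benzaldehyde, via hydroxymethyl phenol 16 (not isolated)
Conditions: MgCl2 (2 equiv), Et3N (4 equiv), (CH2O)n (6 equiv), MeCN, reflux; cold aq NH4Cl
Reagents that add atoms: paraformaldehyde (formaldehyde), C=O
Why: Magnesium-mediated ortho-formylation (Casnati–Skattebøl), in which formaldehyde is delivered within the magnesium phenoxide to the only free ortho position and the resulting benzylic alkoxide is oxidised by a second formaldehyde through hydride transfer, so the position between the two MOM ethers is not attacked.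

Step 8
Reactants: 18 4-hydroxybenzaldehyde; 6 chloromethyl methyl ether
Product: 19 4-(methoxymethoxy)benzaldehyde
Conditions: MOMCl (1.3 equiv), i-Pr2NEt (1.5 equiv), CH2Cl2, 0 °C to rt
Reagents that add atoms: chloromethyl methyl ether, COCCl
Why: Williamson-type etherification of the single phenol, needed because a free 4-hydroxyl would compete as an oxygen nucleophile in step 10.

Step 9
Reactants: 19 4-(methoxymethoxy)benzaldehyde; 20 nitromethane
Product: 21 (E)-1-(methoxymethoxy)-4-(2-nitroethenyl)benzene
Conditions: MeNO2 (solvent), NH4OAc (0.3 equiv), 90 °C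
Reagents that add atoms: nitromethane, C[N+](=O)[O-]
Why: Henry condensation with loss of water under NH4OAc catalysis should give the conjugated nitroalkene as the thermodynamically favoured E isomer, and the absence of added strong acid spares the MOM ether.

Step 10
Reactants: 17 2-hydroxy-4,6-bis(methoxymethoxy)-3-(2-methylbut-3-en-2-yl)benzaldehyde; 21 (E)-1-(methoxymethoxy)-4-(2-nitroethenyl)benzene
Product: 23 racemic 5,7-bis(methoxymethoxy)-2-[4-(methoxymethoxy)phenyl]-8-(2-methylbut-3-en-2-yl)-3-nitro-2H-chromene, via nitrochromanol 22 (not isolated)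
Conditions: DABCO (0.5 equiv), 21 (1.5 equiv), MeCN, 60 °C
Reagents that add atoms: (E)-1-(methoxymethoxy)-4-(2-nitroethenyl)benzene (21), COCOc1ccc(/C=C/[N+](=O)[O-])cc1
Why: DABCO-promoted oxa-Michael/Henry/dehydration cascade of a salicylaldehyde with a β-nitrostyrene, in which the phenoxide adds to the benzylic carbon of the nitroalkene, the nitronate closes onto the aldehyde (6-exo-trig) and water is lost to give the 3-nitro-2H-chromene; C2 is formed racemic and becomes sp2 in step 11.

Step 11
Reactants: 23 racemic 5,7-bis(methoxymethoxy)-2-[4-(methoxymethoxy)phenyl]-8-(2-methylbut-3-en-2-yl)-3-nitro-2H-chromene; 24 hydrogen peroxide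
Product: 27 3-hydroxy-5,7-bis(methoxymethoxy)-2-[4-(methoxymethoxy)phenyl]-8-(2-methylbut-3-en-2-yl)-4H-chromen-4-one, via nitro epoxide 25 (not isolated), via hydroperoxy ketone 26 (not isolated)
Conditions: 30% H2O2 (6 equiv), 2 M NaOH, MeOH/THF, 0 °C to rt
Reagents that add atoms: hydrogen peroxide, OO
Why: Alkaline hydrogen peroxide conversion of a 2-aryl-3-nitro-2H-chromene into a flavonol, by Weitz–Scheffer epoxidation of the nitroalkene, opening of the nitro epoxide at C4 by hydroperoxide with loss of nitrite to give the C3 ketone, Kornblum–DeLaMare-type loss of water to the 3,4-dione and enolisation to the 3-hydroxychromone; the isolated vinyl group and the MOM ethers do not react with the hydroperoxide anion.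

Step 12
Reactants: 27 3-hydroxy-5,7-bis(methoxymethoxy)-2-[4-(methoxymethoxy)phenyl]-8-(2-methylbut-3-en-2-yl)-4H-chromen-4-one
Product: 28 3,5,7-trihydroxy-2-(4-hydroxyphenyl)-8-(2-methylbut-3-en-2-yl)-4H-chromen-4-one (target)
Conditions: 3 M HCl, MeOH/THF, 45 °C
Reagents that add atoms: none
Why: Acid-catalysed acetal exchange of the three MOM ethers with methanol, run with dilute acid at moderate temperature because the monosubstituted vinyl group next to a quaternary carbon protonates only under much harsher conditions, so cyclisation onto the 7-hydroxyl is not expected.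

**Compound list**

1 | phloroglucinol (benzene-1,3,5-triol) | Oc1cc(O)cc(O)c1 | starting material
2 | glyoxylic acid (used as monohydrate) | O=CC(=O)O | starting material
3 | racemic 2,4,6-trihydroxymandelic acid | OC(C(=O)O)c1c(O)cc(O)cc1O | intermediate
4 | racemic 3,4,6-trihydroxybenzofuran-2(3H)-one | O=C1Oc2cc(O)cc(O)c2C1O | intermediate
5 | 4,6-dihydroxybenzofuran-2(3H)-one | O=C1Cc2c(O)cc(O)cc2O1 | intermediate
6 | chloromethyl methyl ether | COCCl | starting material
7 | 4,6-bis(methoxymethoxy)benzofuran-2(3H)-one | O=C1Cc2c(OCOC)cc(OCOC)cc2O1 | intermediate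
8 | iodomethane | CI | starting material
9 | racemic 4,6-bis(methoxymethoxy)-3-methylbenzofuran-2(3H)-one | CC1C(=O)Oc2cc(OCOC)cc(OCOC)c21 | intermediate
10 | 4,6-bis(methoxymethoxy)-3,3-dimethylbenzofuran-2(3H)-one | CC1(C)C(=O)Oc2cc(OCOC)cc(OCOC)c21 | intermediate
11 | racemic 4,6-bis(methoxymethoxy)-3,3-dimethyl-2,3-dihydrobenzofuran-2-ol | CC1(C)C(O)Oc2cc(OCOC)cc(OCOC)c21 | intermediate
12 | methyltriphenylphosphonium bromide | C[P+](c1ccccc1)(c1ccccc1)c1ccccc1.[Br-] | starting material
13 | 2-[2-hydroxy-4,6-bis(methoxymethoxy)phenyl]-2-methylpropanal (present as its phenoxide) | CC(C)(C=O)c1c(O)cc(OCOC)cc1OCOC | intermediate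
14 | 3,5-bis(methoxymethoxy)-2-(2-methylbut-3-en-2-yl)phenol | C=CC(C)(C)c1c(O)cc(OCOC)cc1OCOC | intermediate
15 | paraformaldehyde (source of formaldehyde) | C=O | starting material
16 | 2-(hydroxymethyl)-3,5-bis(methoxymethoxy)-6-(2-methylbut-3-en-2-yl)phenol (present as its magnesium salt) | C=CC(C)(C)c1c(O)c(CO)c(OCOC)cc1OCOC | intermediate
17 | 2-hydroxy-4,6-bis(methoxymethoxy)-3-(2-methylbut-3-en-2-yl)benzaldehyde | C=CC(C)(C)c1c(O)c(C=O)c(OCOC)cc1OCOC | intermediate
18 | 4-hydroxybenzaldehyde | O=Cc1ccc(O)cc1 | starting material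
19 | 4-(methoxymethoxy)benzaldehyde | COCOc1ccc(C=O)cc1 | intermediate
20 | nitromethane | C[N+](=O)[O-] | starting material
21 | (E)-1-(methoxymethoxy)-4-(2-nitroethenyl)benzene | COCOc1ccc(/C=C/[N+](=O)[O-])cc1 | intermediate
22 | 5,7-bis(methoxymethoxy)-2-[4-(methoxymethoxy)phenyl]-8-(2-methylbut-3-en-2-yl)-3-nitrochroman-4-ol (stereoisomer mixture) | C=CC(C)(C)c1c(OCOC)cc(OCOC)c2C(O)C([N+](=O)[O-])C(c3ccc(OCOC)cc3)Oc12 | intermediate
23 | racemic 5,7-bis(methoxymethoxy)-2-[4-(methoxymethoxy)phenyl]-8-(2-methylbut-3-en-2-yl)-3-nitro-2H-chromene | C=CC(C)(C)c1c(OCOC)cc(OCOC)c2C=C([N+](=O)[O-])C(c3ccc(OCOC)cc3)Oc12 | intermediate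
24 | hydrogen peroxide | OO | starting material
25 | 3,4-epoxy-5,7-bis(methoxymethoxy)-2-[4-(methoxymethoxy)phenyl]-8-(2-methylbut-3-en-2-yl)-3-nitrochroman (stereoisomer mixture) | C=CC(C)(C)c1c(OCOC)cc(OCOC)c2C3OC3([N+](=O)[O-])C(c4ccc(OCOC)cc4)Oc12 | intermediate
26 | 4-hydroperoxy-5,7-bis(methoxymethoxy)-2-[4-(methoxymethoxy)phenyl]-8-(2-methylbut-3-en-2-yl)chroman-3-one (stereoisomer mixture) | C=CC(C)(C)c1c(OCOC)cc(OCOC)c2C(OO)C(=O)C(c3ccc(OCOC)cc3)Oc12 | intermediate
27 | 3-hydroxy-5,7-bis(methoxymethoxy)-2-[4-(methoxymethoxy)phenyl]-8-(2-methylbut-3-en-2-yl)-4H-chromen-4-one | C=CC(C)(C)c1c(OCOC)cc(OCOC)c2c(=O)c(O)c(-c3ccc(OCOC)cc3)oc12 | intermediate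
28 | 3,5,7-trihydroxy-2-(4-hydroxyphenyl)-8-(2-methylbut-3-en-2-yl)-4H-chromen-4-one | C=CC(C)(C)c1c(O)cc(O)c2c(=O)c(O)c(-c3ccc(O)cc3)oc12 | target

**Step count and risks**

Total step count: 12 (steps 8 and 9 form the side branch to the nitrostyrene).
Longest linear sequence: 10 steps (steps 1 to 7, then 10 to 12).

The three steps most likely to fail:

1. Step 10. The oxa-Michael addition of a phenoxide flanked by the quaternary carbon may be slow, and the aldehyde, which carries two donor oxygens, is a weak electrophile for the Henry closure. Retro-Michael reaction and oligomerisation of the nitrostyrene could then outrun ring closure. The fallback sets out from 17 and comes back at 27, building ring C from an ortho-hydroxyacetophenone instead. Addition of MeMgBr (3 equiv, THF, 0 °C) to 17 should give the racemic carbinol 2-(1-hydroxyethyl)-3,5-bis(methoxymethoxy)-6-(2-methylbut-3-en-2-yl)phenol F1. Oxidation with MnO2 in CH2Cl2 should give 1-[2-hydroxy-4,6-bis(methoxymethoxy)-3-(2-methylbut-3-en-2-yl)phenyl]ethan-1-one F2. Claisen–Schmidt condensation of F2 with 19 (KOH, EtOH, rt) should give the chalcone (E)-1-[2-hydroxy-4,6-bis(methoxymethoxy)-3-(2-methylbut-3-en-2-yl)phenyl]-3-[4-(methoxymethoxy)phenyl]prop-2-en-1-one F3. Algar–Flynn–Oyamada oxidation (H2O2, NaOH, MeOH, 0 °C to rt) should then close ring C and give 27.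

2. Step 11. Under alkaline peroxide the electron-rich nitrochromene may open by retro-oxa-Michael reaction of the nitronate, or be cleaved oxidatively at C3–C4, and the flavonol formed may degrade on long exposure to base and oxidant. The fallback sets out from 17 (with 19 for ring B) and comes back at 27; it introduces the C3 oxygen through a carbon–boron bond on a preformed flavone. Homologation of 19 with dimethyl (1-diazo-2-oxopropyl)phosphonate (K2CO3, MeOH; Seyferth–Gilbert/Ohira–Bestmann) should give 1-ethynyl-4-(methoxymethoxy)benzene F4. Its lithium acetylide (n-BuLi, THF, −78 °C, 2.5 equiv) should add to 17 to give the racemic propargylic alcohol 2-{1-hydroxy-3-[4-(methoxymethoxy)phenyl]prop-2-yn-1-yl}-3,5-bis(methoxymethoxy)-6-(2-methylbut-3-en-2-yl)phenol F5. MnO2 oxidation should give the ynone 1-[2-hydroxy-4,6-bis(methoxymethoxy)-3-(2-methylbut-3-en-2-yl)phenyl]-3-[4-(methoxymethoxy)phenyl]prop-2-yn-1-one F6. DMAP-catalysed 6-endo-dig oxa-Michael cyclisation (DMF, rt) should give the flavone 5,7-bis(methoxymethoxy)-2-[4-(methoxymethoxy)phenyl]-8-(2-methylbut-3-en-2-yl)-4H-chromen-4-one F7. Lithiation of F7 at C3 with LiN(i-Pr)2 (THF, −78 °C), trapping with B(OMe)3 and oxidation of the boronate with H2O2/AcOH should give 27.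

3. Step 1. The first-formed mandelic acid may ionise at the benzylic carbon and be attacked by a second phloroglucinol ring, leading to diarylacetic acid and oligomers, above all during acidification. The fallback sets out from 1 and comes back at 5, using an acyl group that deactivates the ring after one substitution. Exhaustive O-methylation of 1 (Me2SO4, K2CO3, acetone, reflux) should give 1,3,5-trimethoxybenzene F8. Friedel–Crafts acylation with ethyl chlorooxoacetate (TiCl4, CH2Cl2, 0 °C) should give ethyl 2-oxo-2-(2,4,6-trimethoxyphenyl)acetate F9. Ionic hydrogenation of the aryl ketone (Et3SiH, CF3CO2H, rt) should give ethyl 2-(2,4,6-trimethoxyphenyl)acetate F10. BBr3 (CH2Cl2, −78 °C to rt) followed by warm dilute HCl should remove the three methyl groups and close the lactone to 5.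

Further compounds
F1 | step 10 | racemic 2-(1-hydroxyethyl)-3,5-bis(methoxymethoxy)-6-(2-methylbut-3-en-2-yl)phenol | C=CC(C)(C)c1c(O)c(C(C)O)c(OCOC)cc1OCOC
F2 | step 10 | 1-[2-hydroxy-4,6-bis(methoxymethoxy)-3-(2-methylbut-3-en-2-yl)phenyl]ethan-1-one | C=CC(C)(C)c1c(O)c(C(C)=O)c(OCOC)cc1OCOC
F3 | step 10 | (E)-1-[2-hydroxy-4,6-bis(methoxymethoxy)-3-(2-methylbut-3-en-2-yl)phenyl]-3-[4-(methoxymethoxy)phenyl]prop-2-en-1-one | C=CC(C)(C)c1c(O)c(C(=O)/C=C/c2ccc(OCOC)cc2)c(OCOC)cc1OCOC
F4 | step 11 | 1-ethynyl-4-(methoxymethoxy)benzene | C#Cc1ccc(OCOC)cc1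
F5 | step 11 | racemic 2-{1-hydroxy-3-[4-(methoxymethoxy)phenyl]prop-2-yn-1-yl}-3,5-bis(methoxymethoxy)-6-(2-methylbut-3-en-2-yl)phenol | C=CC(C)(C)c1c(O)c(C(O)C#Cc2ccc(OCOC)cc2)c(OCOC)cc1OCOC
F6 | step 11 | 1-[2-hydroxy-4,6-bis(methoxymethoxy)-3-(2-methylbut-3-en-2-yl)phenyl]-3-[4-(methoxymethoxy)phenyl]prop-2-yn-1-one | C=CC(C)(C)c1c(O)c(C(=O)C#Cc2ccc(OCOC)cc2)c(OCOC)cc1OCOC
F7 | step 11 | 5,7-bis(methoxymethoxy)-2-[4-(methoxymethoxy)phenyl]-8-(2-methylbut-3-en-2-yl)-4H-chromen-4-one | C=CC(C)(C)c1c(OCOC)cc(OCOC)c2c(=O)cc(-c3ccc(OCOC)cc3)oc12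
F8 | step 1 | 1,3,5-trimethoxybenzene | COc1cc(OC)cc(OC)c1
F9 | step 1 | ethyl 2-oxo-2-(2,4,6-trimethoxyphenyl)acetate | CCOC(=O)C(=O)c1c(OC)cc(OC)cc1OC
F10 | step 1 | ethyl 2-(2,4,6-trimethoxyphenyl)acetate | CCOC(=O)Cc1c(OC)cc(OC)cc1OC
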